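**Analysis of the target**

The target (22) is a linear tridepside with no stereocentre. It holds three benzene rings and no other ring, joined by two aryl ester bonds. Ring A is an orsellinic acid unit (C1 CO2H, C2 OH, C6 CH3) whose O4 carries the ring B acyl group. Ring B is a second orsellinoyl unit (C2 OH, C6 CH3) whose O4 carries ring C. Ring C is a 3,4,6-trihydroxy-2-methylbenzoyl group, an orsellinoyl unit with one more hydroxyl between the methyl group and the para oxygen. The sensitive groups are the two depside esters (each an ester of a phenol para to a carbonyl group, so hydroxide, alkoxides and amines cleave or transfer them), the hydroquinone/catechol array of ring C (air-oxidised to a quinone once free) and the salicylic acid of ring A (decarboxylation on heating). The difficulty is regiochemical: five phenols and one acid on three similar rings must be told apart, both acyl carbons are flanked by two ortho substituents, and the last step must free everything without touching an aryl ester, which restricts protection to benzyl groups and hydrogenolysis. The route rests on ring A: its C1 (carboxyl), C2 (OH), C4 (ester oxygen) and C6 (methyl) are the C1, C2, C4 and C6 of a 6-methyl-2,4-dioxocyclohexane-1-carboxylate. At that oxidation level the C4 oxygen is a vinylogous acid oxygen, distinct from the C2 oxygen, and can be acylated before any phenol of ring A exists.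

**Retrosynthetic reasoning**

The target 22 is traced back to its fully benzylated form 21 (four benzyl ethers on rings B and C, benzyl ester on ring A). Hydrogenolysis is the one deprotection that leaves both depside esters alone, so every protecting group is chosen to fall in that step. The ring A C2 hydroxyl is left free in 21 because it is hydrogen-bonded to the ester and never has to react.

In 21 the aromatic ring A is taken back to a cyclohexenone. Removing the C1–C6 double bond and tautomerising gives selenide 18 and, before it, enol ester 17. The forward reaction has to introduce one unsaturation between C1 and C6. C1 is the acidic carbon of a β-keto ester, so a selenium group can be placed there and removed by syn elimination with the single C6 hydrogen. The resulting cross-conjugated dienone 20 is the keto tautomer of the phenol, and the ring A hydroxyl appears at this point without ever having been protected.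

The enol ester C–O bond of 17 (ring B carbonyl to O4 of ring A) is cut next, giving dione 4 and acid chloride 16, made from acid 15. Cutting here and not at the phenol stage means the acylation partner is a highly nucleophilic 1,3-dione enolate with two unlike oxygens. O4 is remote from the ester-bearing C1, while O2 is crowded by it, so the bulky acyl group should go to O4 without a protecting group on ring A.

Dione 4 is disconnected at C1–C6 and C3–C4 into benzyl 3-oxobutanoate 1 and benzyl (E)-but-2-enoate 2, through Michael adduct 3. Both are commercial esters, so the annulation is the first step of the ring A line. The benzyl ester is installed here because it must survive to the end and leave by hydrogenolysis.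

Acid 15 is taken back to aldehyde 14, then to phenol 13, and the ring C carbonyl–O4 bond is cut to give 2,4-dihydroxy-6-methylbenzaldehyde 11 and acid chloride 12 (from acid 10). The formyl group serves as the masked carboxyl of ring B. It chelates the C2 hydroxyl so that only O4 is acylated, and it is oxidised to the acid under conditions that do not touch an aryl ester. The C2 hydroxyl of ring B is benzylated after the esterification because an ortho-protected acid is needed for clean acid chloride formation.

Acid 10 comes from aldehyde 9 by oxidation, and 9 from the tribenzyl ether 8 by formylation at the position between the methyl group and an ether oxygen. Ether 8 is the protected form of triol 7, the reduction product of hydroxyquinone 6, which arises from orcinol 5 by oxidation para to one hydroxyl. This puts the extra ring C oxygen in first and the carboxyl carbon in last, each at the position the substituents already present direct to.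

**Alternatives that were turned down**

Alternative 1: Ring B would be built by benzannulation, cutting its C1–C2, C2–C3 and C4–C5 bonds. The precursors are diazo ketone A2, in which the differentiated ring A phenol A4 is already esterified with an acyclic acid, and siloxyalkyne A3.
- Forward key step: irradiation of A2 expels nitrogen and Wolff rearrangement gives a vinylketene, which adds A3 in a [2+2] step to a cyclobutenone. Four-electron ring opening and six-electron closure then give A1, the ring A–ring B depside with the ring B C2 hydroxyl free and O4 silylated.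
- For it: the depside ester is made on an unhindered acyclic acid, and the two ring B oxygens leave the key step differentiated. On both points it is stronger than the chosen route, which must benzylate 13 and use the hindered chloride 16.
- Against it: A2 combines a diazo group, an electron-poor alkene (open to dipolar cycloaddition) and an activated aryl ester, and needs several steps including diazo transfer. A3 must be prepared, and A4 needs three or four steps of phenol differentiation. The photochemical step is spent on ring B, the one ring whose full substitution pattern is commercial as 11.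
- Comparison: the chosen strategy puts its constructive step on ring A, where it removes protecting-group work, and reaches the ring A–ring B ester in fewer operations.

Alternative 2: Only ring C is addressed. Its C6–CH3 and C5–O bonds are cut, leading back to chloroaryl oxazoline A6.
- Forward key step: directed lithiation of A6 between the oxazoline and the chlorine and loss of chloride give the C5–C6 aryne. A methyl carbanion adds at C6 under guidance of the oxazoline, and the C5 aryl anion is borylated and oxidised in the same pot to give A5.
- For it: both missing ring C substituents are placed with a regiochemistry fixed by the mechanism. This is stronger than the chosen route, whose ring C depends on the intrinsic selectivity of an oxidation (step 2) and a formylation (step 4).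
- Against it: A5 carries methyl ethers that cannot be removed at the end without cleaving the depside esters, so they must be exchanged for benzyl ethers before coupling. The di-ortho-substituted aryl oxazoline is unmasked only under forcing conditions. With the preparation of A6 the sequence is clearly longer than steps 2 to 5 and needs two cryogenic organolithium operations.
- Comparison: it contributes nothing to the ring A–ring B problem. The chosen route builds ring C by four classical steps from 5 and keeps benzyl as the only protecting group.

Alternative 3: Ring B and the ring A–ring B ester are made together by cutting the ring B carbonyl–O bond and the ring B C1–C6 bond, back to phenol A4 and diketo-dioxinone A8.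
- Forward key step: heating A8 causes cycloreversion to an acylketene, which acylates A4. The aryl 3,5,7-trioxooctanoate closes by aldol condensation of its C2 onto the C7 ketone and dehydrates to the resorcylate A7.
- For it: no hindered benzoic acid has to be activated for this ester, and ring B emerges with both hydroxyls free, of which only O4 is nucleophilic, so ring C can be attached without protecting ring B. On the mildness of the ester formation it is stronger than the chosen route.
- Against it: A8 needs several steps, and A4 needs its two phenols differentiated over three or four steps. The aryl triketo ester is an activated ester exposed to the base that triggers the aldol step, so transacylation competes. The cyclisation must also be steered away from pyranone formation.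
- Comparison: the chosen strategy offers a ring A partner that needs no phenol differentiation (4 comes in one step from two bulk esters) and a hindered acylation that takes place on a very nucleophilic dione enolate.

Key step: step 1

Remark: the target has no stereocentre; 3, 4, 17, 18 and 19 are racemic and drawn as one enantiomer. Compounds 1, 2, 5 and 11 and NaOCH2Ph in benzyl alcohol are taken as commercial.

**Route**

Step 1
Reactants: 1 benzyl 3-oxobutanoate; 2 benzyl (E)-but-2-enoate
Product: 4 benzyl (1S,6R)-6-methyl-2,4-dioxocyclohexane-1-carboxylate (racemic trans), via Michael adduct 3 (not isolated)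
Conditions: NaOCH2Ph (1.1 equiv, 1.0 M in PhCH2OH), toluene, 90 °C; then cold aq HCl
Reagents that add atoms: none
Why: Benzyloxide deprotonates 1 at C2 and the stabilised enolate adds to the β-carbon of 2 (conjugate addition, new C1–C6 bond of ring A), giving 3 as its enolate. Proton exchange under the equilibrating alkoxide conditions makes the methyl ketone enolate available, and its carbon attacks the crotonate-derived ester carbonyl (Dieckmann condensation, new C3–C4 bond) with loss of benzyloxide. The ring closes in the 6-exo-trig mode; closure from any other carbanion of 3 would give a four-membered ring and does not compete. The 1,3-dione formed is deprotonated at once to a vinylogous carboxylate, and this last step pulls the reversible Michael and Claisen equilibria towards product. The closest known reaction type is the alkoxide-mediated Michael–Dieckmann condensation of alkyl acetoacetates with alkyl crotonates to alkyl dihydroorsellinates. C6 is set in the conjugate addition without control (racemate), and C1, still acidic between ketone and ester, equilibrates to the trans isomer with methyl and ester both equatorial; both centres are erased in step 11. The selectivity needed is C-alkylation of 1 at C2 and an alkoxide matched to the esters, so that ester exchange is degenerate; the sodium enolate of 4 is extracted into water, benzyl alcohol is washed out, and cold acid sets 4 free.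

Step 2
Reactants: 5 orcinol (5-methylbenzene-1,3-diol)
Product: 6 2-hydroxy-6-methylcyclohexa-2,5-diene-1,4-dione
Conditions: (KSO3)2NO (2.2 equiv), KH2PO4, H2O/acetone, 0 °C to rt
Reagents that add atoms: potassium nitrosodisulfonate (Fremy's salt), [K+].[K+].[O]N(S(=O)(=O)[O-])S(=O)(=O)[O-]
Why: Teuber oxidation: one nitroxyl radical makes the phenoxyl radical and a second couples at the carbon para to that oxygen, which is the position between the other hydroxyl and the methyl group; loss of imidodisulfonate gives the hydroxy-para-quinone. The two such positions of 5 are equivalent by symmetry, so one regioisomer is expected.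

Step 3
Reactants: 6 2-hydroxy-6-methylcyclohexa-2,5-diene-1,4-dione
Product: 8 1,2,5-tris(benzyloxy)-3-methylbenzene, via triol 7 (not isolated)
Conditions: Na2S2O4, THF/H2O, rt; then BnBr, K2CO3, DMF, 60 °C, under Ar
Reagents that add atoms: benzyl bromide, BrCc1ccccc1
Why: Dithionite reduces the quinone to the air-sensitive triol 7, which is carried on crude under argon into a threefold Williamson ether synthesis.

Step 4
Reactants: 8 1,2,5-tris(benzyloxy)-3-methylbenzene
Product: 9 3,4,6-tris(benzyloxy)-2-methylbenzaldehyde
Conditions: POCl3, DMF, 0 to 60 °C; then H2O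
Reagents that add atoms: N,N-dimethylformamide, CN(C)C=O; water, O
Why: Vilsmeier–Haack formylation; the position between the methyl group and the C5 ether is ortho to one benzyloxy group and para to another, the site at which 1,2,4-trialkoxybenzenes and 3,5-dialkoxytoluenes are formylated. The only other free position lies between two benzyloxy groups and is more hindered.

Step 5
Reactants: 9 3,4,6-tris(benzyloxy)-2-methylbenzaldehyde
Product: 10 3,4,6-tris(benzyloxy)-2-methylbenzoic acid
Conditions: NaClO2, NaH2PO4, 2-methylbut-2-ene, t-BuOH/THF/H2O, rt
Reagents that add atoms: sodium chlorite, [Na+].[O-]Cl=O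
Why: Pinnick oxidation; chlorous acid oxidises the hindered aldehyde, and the alkene scavenges hypochlorous acid so that the electron-rich ring is not chlorinated. Benzyl ethers are inert.

Step 6
Reactants: 10 3,4,6-tris(benzyloxy)-2-methylbenzoic acid; 11 2,4-dihydroxy-6-methylbenzaldehyde
Product: 13 4-formyl-3-hydroxy-5-methylphenyl 3,4,6-tris(benzyloxy)-2-methylbenzoate, via acid chloride 12 (not isolated)
Conditions: (COCl)2, cat. DMF, CH2Cl2, 0 °C to rt, evaporate; then 11, Et3N, CH2Cl2, 0 °C to rt
Reagents that add atoms: none
Why: Acid chloride formation, then phenol acylation as in classical depside synthesis. The C4 hydroxyl of 11 (para to the formyl group, the more acidic one) is acylated, while the C2 hydroxyl is held in a hydrogen bond to the formyl oxygen and stays free.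

Step 7
Reactants: 13 4-formyl-3-hydroxy-5-methylphenyl 3,4,6-tris(benzyloxy)-2-methylbenzoate
Product: 14 3-(benzyloxy)-4-formyl-5-methylphenyl 3,4,6-tris(benzyloxy)-2-methylbenzoate
Conditions: BnBr, K2CO3, DMF, rt
Reagents that add atoms: benzyl bromide, BrCc1ccccc1
Why: Williamson ether synthesis on the chelated ortho-hydroxy aldehyde. The aryl ester is shielded by the two ortho substituents of its acyl group and should survive anhydrous carbonate at room temperature.

Step 8
Reactants: 14 3-(benzyloxy)-4-formyl-5-methylphenyl 3,4,6-tris(benzyloxy)-2-methylbenzoate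
Product: 15 2-(benzyloxy)-6-methyl-4-{[3,4,6-tris(benzyloxy)-2-methylbenzoyl]oxy}benzoic acid
Conditions: NaClO2, NaH2PO4, 2-methylbut-2-ene, t-BuOH/THF/H2O, rt
Reagents that add atoms: sodium chlorite, [Na+].[O-]Cl=O
Why: Pinnick oxidation under buffered, weakly acidic conditions unmasks the ring B carboxyl without touching the depside ester or the benzyl ethers.

Step 9
Reactants: 15 2-(benzyloxy)-6-methyl-4-{[3,4,6-tris(benzyloxy)-2-methylbenzoyl]oxy}benzoic acid; 4 benzyl (1S,6R)-6-methyl-2,4-dioxocyclohexane-1-carboxylate
Product: 17 benzyl (1S,6R)-4-{[2-(benzyloxy)-6-methyl-4-{[3,4,6-tris(benzyloxy)-2-methylbenzoyl]oxy}benzoyl]oxy}-6-methyl-2-oxocyclohex-3-ene-1-carboxylate (racemic trans), via acid chloride 16 (not isolated)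
Conditions: (COCl)2, cat. DMF, CH2Cl2, 0 °C to rt, evaporate; then 4 (1.05 equiv), Et3N, CH2Cl2, −20 to 0 °C
Reagents that add atoms: none
Why: O-Acylation of the triethylammonium enolate of a cyclic 1,3-dione by an acid chloride, the standard way to 3-acyloxy-enones. Of the two enolate oxygens, O2 is crowded by the ester-bearing C1 while O4 is flanked only by CH2, so the di-ortho-substituted aroyl chloride should go to O4. No acyl-transfer catalyst is used, so the enol ester does not rearrange to the C-acyl isomer.

Step 10
Reactants: 17 benzyl (1S,6R)-4-{[2-(benzyloxy)-6-methyl-4-{[3,4,6-tris(benzyloxy)-2-methylbenzoyl]oxy}benzoyl]oxy}-6-methyl-2-oxocyclohex-3-ene-1-carboxylate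
Product: 18 benzyl (1S,6R)-4-{[2-(benzyloxy)-6-methyl-4-{[3,4,6-tris(benzyloxy)-2-methylbenzoyl]oxy}benzoyl]oxy}-6-methyl-2-oxo-1-(phenylselanyl)cyclohex-3-ene-1-carboxylate (racemic; selenium trans to the C6 methyl)
Conditions: PhSeCl, pyridine, CH2Cl2, 0 °C
Reagents that add atoms: benzeneselenenyl chloride, Cl[Se]c1ccccc1
Why: α-Selenenylation of a β-keto ester through its enol. In the enol the C6 methyl group is pseudoaxial to avoid allylic strain with the C1 ester, so the electrophile enters from the opposite face and the selenium ends cis to the C6 hydrogen, as the syn elimination requires. The new quaternary centre is set by this substrate control and disappears in step 11.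

Step 11
Reactants: 18 benzyl (1S,6R)-4-{[2-(benzyloxy)-6-methyl-4-{[3,4,6-tris(benzyloxy)-2-methylbenzoyl]oxy}benzoyl]oxy}-6-methyl-2-oxo-1-(phenylselanyl)cyclohex-3-ene-1-carboxylate
Product: 21 benzyl 4-{[2-(benzyloxy)-6-methyl-4-{[3,4,6-tris(benzyloxy)-2-methylbenzoyl]oxy}benzoyl]oxy}-2-hydroxy-6-methylbenzoate, via selenoxide 19 (not isolated), via dienone tautomer 20 (not isolated)
Conditions: 30% aq H2O2 (2.5 equiv), CH2Cl2, 0 °C to rt
Reagents that add atoms: none
Why: Oxidation to the selenoxide and syn elimination with the only β-hydrogen (C6–H) form the C1–C6 double bond. The cross-conjugated dienone 20 is the keto tautomer of a phenol and enolises at once, so the ring A hydroxyl appears hydrogen-bonded to the benzyl ester. Both steps are known reaction types (selenoxide elimination of α-seleno β-keto esters, aromatisation of cyclohexenones by dehydrogenation).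

Step 12
Reactants: 21 benzyl 4-{[2-(benzyloxy)-6-methyl-4-{[3,4,6-tris(benzyloxy)-2-methylbenzoyl]oxy}benzoyl]oxy}-2-hydroxy-6-methylbenzoate
Product: 22 2-hydroxy-4-({2-hydroxy-6-methyl-4-[(3,4,6-trihydroxy-2-methylbenzoyl)oxy]benzoyl}oxy)-6-methylbenzoic acid (target)
Conditions: H2 (1 atm), 10% Pd/C, THF/EtOAc, rt; filtration and concentration under N2
Reagents that add atoms: none
Why: Hydrogenolysis removes the four benzyl ethers and the benzyl ester in one operation and leaves both aryl esters intact, the usual last step of depside syntheses. Compound 21 must be freed of selenium residues beforehand, and the product is kept from air because of the ring C hydroquinone.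

**Compound list**

1 | benzyl 3-oxobutanoate | CC(=O)CC(=O)OCc1ccccc1 | starting material
2 | benzyl (E)-but-2-enoate | C/C=C/C(=O)OCc1ccccc1 | starting material
3 | dibenzyl 2-acetyl-3-methylpentanedioate (racemic, mixture of diastereomers) | CC(=O)C(C(=O)OCc1ccccc1)C(C)CC(=O)OCc1ccccc1 | intermediate (not isolated)
4 | benzyl (1S,6R)-6-methyl-2,4-dioxocyclohexane-1-carboxylate (racemic, trans) | C[C@@H]1CC(=O)CC(=O)[C@H]1C(=O)OCc1ccccc1 | intermediate
5 | orcinol (5-methylbenzene-1,3-diol) | Cc1cc(O)cc(O)c1 | starting material
6 | 2-hydroxy-6-methylcyclohexa-2,5-diene-1,4-dione | CC1=CC(=O)C=C(O)C1=O | intermediate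
7 | 6-methylbenzene-1,2,4-triol | Cc1cc(O)cc(O)c1O | intermediate (not isolated)
8 | 1,2,5-tris(benzyloxy)-3-methylbenzene | Cc1cc(OCc2ccccc2)cc(OCc2ccccc2)c1OCc1ccccc1 | intermediate
9 | 3,4,6-tris(benzyloxy)-2-methylbenzaldehyde | Cc1c(C=O)c(OCc2ccccc2)cc(OCc2ccccc2)c1OCc1ccccc1 | intermediate
10 | 3,4,6-tris(benzyloxy)-2-methylbenzoic acid | Cc1c(C(=O)O)c(OCc2ccccc2)cc(OCc2ccccc2)c1OCc1ccccc1 | intermediate
11 | 2,4-dihydroxy-6-methylbenzaldehyde | Cc1cc(O)cc(O)c1C=O | starting material
12 | 3,4,6-tris(benzyloxy)-2-methylbenzoyl chloride | Cc1c(C(=O)Cl)c(OCc2ccccc2)cc(OCc2ccccc2)c1OCc1ccccc1 | intermediate (not isolated)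
13 | 4-formyl-3-hydroxy-5-methylphenyl 3,4,6-tris(benzyloxy)-2-methylbenzoate | Cc1cc(OC(=O)c2c(C)c(OCc3ccccc3)c(OCc3ccccc3)cc2OCc2ccccc2)cc(O)c1C=O | intermediate
14 | 3-(benzyloxy)-4-formyl-5-methylphenyl 3,4,6-tris(benzyloxy)-2-methylbenzoate | Cc1cc(OC(=O)c2c(C)c(OCc3ccccc3)c(OCc3ccccc3)cc2OCc2ccccc2)cc(OCc2ccccc2)c1C=O | intermediate
15 | 2-(benzyloxy)-6-methyl-4-{[3,4,6-tris(benzyloxy)-2-methylbenzoyl]oxy}benzoic acid | Cc1cc(OC(=O)c2c(C)c(OCc3ccccc3)c(OCc3ccccc3)cc2OCc2ccccc2)cc(OCc2ccccc2)c1C(=O)O | intermediate
16 | 2-(benzyloxy)-6-methyl-4-{[3,4,6-tris(benzyloxy)-2-methylbenzoyl]oxy}benzoyl chloride | Cc1cc(OC(=O)c2c(C)c(OCc3ccccc3)c(OCc3ccccc3)cc2OCc2ccccc2)cc(OCc2ccccc2)c1C(=O)Cl | intermediate (not isolated)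
17 | benzyl (1S,6R)-4-{[2-(benzyloxy)-6-methyl-4-{[3,4,6-tris(benzyloxy)-2-methylbenzoyl]oxy}benzoyl]oxy}-6-methyl-2-oxocyclohex-3-ene-1-carboxylate (racemic, trans) | C[C@@H]1CC(OC(=O)c2c(C)cc(OC(=O)c3c(C)c(OCc4ccccc4)c(OCc4ccccc4)cc3OCc3ccccc3)cc2OCc2ccccc2)=CC(=O)[C@H]1C(=O)OCc1ccccc1 | intermediate
18 | benzyl (1S,6R)-4-{[2-(benzyloxy)-6-methyl-4-{[3,4,6-tris(benzyloxy)-2-methylbenzoyl]oxy}benzoyl]oxy}-6-methyl-2-oxo-1-(phenylselanyl)cyclohex-3-ene-1-carboxylate (racemic, selenium trans to methyl) | C[C@@H]1CC(OC(=O)c2c(C)cc(OC(=O)c3c(C)c(OCc4ccccc4)c(OCc4ccccc4)cc3OCc3ccccc3)cc2OCc2ccccc2)=CC(=O)[C@]1([Se]c1ccccc1)C(=O)OCc1ccccc1 | intermediate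
19 | selenoxide of 18: benzyl (1S,6R)-1-(benzeneseleninyl)-4-{[2-(benzyloxy)-6-methyl-4-{[3,4,6-tris(benzyloxy)-2-methylbenzoyl]oxy}benzoyl]oxy}-6-methyl-2-oxocyclohex-3-ene-1-carboxylate (racemic, both configurations at selenium) | C[C@@H]1CC(OC(=O)c2c(C)cc(OC(=O)c3c(C)c(OCc4ccccc4)c(OCc4ccccc4)cc3OCc3ccccc3)cc2OCc2ccccc2)=CC(=O)[C@]1([Se](=O)c1ccccc1)C(=O)OCc1ccccc1 | intermediate (not isolated)
20 | benzyl 4-{[2-(benzyloxy)-6-methyl-4-{[3,4,6-tris(benzyloxy)-2-methylbenzoyl]oxy}benzoyl]oxy}-2-methyl-6-oxocyclohexa-1,4-diene-1-carboxylate | CC1=C(C(=O)OCc2ccccc2)C(=O)C=C(OC(=O)c2c(C)cc(OC(=O)c3c(C)c(OCc4ccccc4)c(OCc4ccccc4)cc3OCc3ccccc3)cc2OCc2ccccc2)C1 | intermediate (not isolated)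
21 | benzyl 4-{[2-(benzyloxy)-6-methyl-4-{[3,4,6-tris(benzyloxy)-2-methylbenzoyl]oxy}benzoyl]oxy}-2-hydroxy-6-methylbenzoate | Cc1cc(OC(=O)c2c(C)cc(OC(=O)c3c(C)c(OCc4ccccc4)c(OCc4ccccc4)cc3OCc3ccccc3)cc2OCc2ccccc2)cc(O)c1C(=O)OCc1ccccc1 | intermediate
22 | 2-hydroxy-4-({2-hydroxy-6-methyl-4-[(3,4,6-trihydroxy-2-methylbenzoyl)oxy]benzoyl}oxy)-6-methylbenzoic acid | Cc1cc(OC(=O)c2c(C)cc(OC(=O)c3c(O)cc(O)c(O)c3C)cc2O)cc(O)c1C(=O)O | target

**Step count and risks**

Total: 12 steps. Longest linear sequence: 11 steps (5 to 22 through steps 2 to 12); the key step 1 feeds in at step 9.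

Step 1 (key step). The conjugate addition is reversible and benzyloxide can itself add to 2, so the sequence may stall at 3 or revert if ring closure is slow. The β-keto ester may also be hydrolysed and lose CO2 if the acidification is not kept cold and brief. Fallback: the two bond formations are separated. From 1 and 2 the Michael adduct 3 is made with catalytic DBU at room temperature and isolated. It is then closed irreversibly with NaH and a trace of benzyl alcohol in THF (hydrogen evolution drives enolate formation), and the route is rejoined at 4. No new compound arises.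

Step 9. Acylation may be spread over O4, O2 and C3 of the dione enolate, or be slow because 16 is hindered, in which case a second acylation of 17 at its β-keto ester enol competes. Fallback: ring A is taken as a ready-made arene. Starting from 16, commercial 2,4-dihydroxy-6-methylbenzoic acid F1 is converted with BnBr and KHCO3 in DMF into benzyl 2,4-dihydroxy-6-methylbenzoate F2. Its C4 hydroxyl is acylated with 16 and Et3N in CH2Cl2 (the C2 hydroxyl is chelated to the ester), which gives 21 directly. The de novo construction of ring A is given up in this case.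

Step 11 (together with step 10). Insufficient facial selectivity in the selenenylation would give a diastereomer of 18 that has no syn hydrogen and cannot eliminate. Peroxide may also attack the vinylogous anhydride, and the seleninic acid/peroxide mixture may oxidise the electron-rich ring C. Fallback: from 17, silylation with Me3SiOTf and Et3N in CH2Cl2 gives benzyl (6R)-4-{[2-(benzyloxy)-6-methyl-4-{[3,4,6-tris(benzyloxy)-2-methylbenzoyl]oxy}benzoyl]oxy}-6-methyl-2-[(trimethylsilyl)oxy]cyclohexa-1,3-diene-1-carboxylate F3 (racemic). Saegusa–Ito oxidation with Pd(OAc)2 (divalent palladium) in MeCN at room temperature then forms the C1–C6 double bond by β-hydride elimination from the palladium enolate, which can reach either face. Tautomerisation returns the route at 21 without selenium and without peroxide.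

Step 2. Over-oxidation and self-condensation of the electron-rich hydroxyquinone in the aqueous medium may erode the material. Fallback: the third oxygen is introduced by formylation and oxygen insertion.
- From 5, benzylation (BnBr, K2CO3, DMF) gives 1,3-bis(benzyloxy)-5-methylbenzene F4.
- Vilsmeier formylation (POCl3, DMF) gives 2,4-bis(benzyloxy)-6-methylbenzaldehyde F5.
- Baeyer–Villiger oxidation with mCPBA in CH2Cl2 gives 2,4-bis(benzyloxy)-6-methylphenyl formate F6.
- Methanolysis (K2CO3, MeOH) gives 2,4-bis(benzyloxy)-6-methylphenol F7.
- Benzylation of F7 returns the route at 8.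

Step 7. Carbonate-mediated cleavage or migration of the aryl ester may compete with the slow alkylation of the chelated phenol, since the phenoxide para to the formyl group is a good leaving group. Fallback: the benzyl ether is installed before the ester.
- From 11, MOMCl and i-Pr2NEt in CH2Cl2 protect the free C4 hydroxyl to give 2-hydroxy-4-(methoxymethoxy)-6-methylbenzaldehyde F8.
- BnBr and K2CO3 in DMF give 2-(benzyloxy)-4-(methoxymethoxy)-6-methylbenzaldehyde F9.
- HCl in MeOH/THF removes the acetal to give 2-(benzyloxy)-4-hydroxy-6-methylbenzaldehyde F10.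
- Acylation of F10 with 12 and Et3N in CH2Cl2 returns the route at 14.

**Further compounds**

F0 | step 1 | none | none
F1 | step 9 | 2,4-dihydroxy-6-methylbenzoic acid | Cc1cc(O)cc(O)c1C(=O)O
F2 | step 9 | benzyl 2,4-dihydroxy-6-methylbenzoate | Cc1cc(O)cc(O)c1C(=O)OCc1ccccc1
F3 | step 11 | benzyl (6R)-4-{[2-(benzyloxy)-6-methyl-4-{[3,4,6-tris(benzyloxy)-2-methylbenzoyl]oxy}benzoyl]oxy}-6-methyl-2-[(trimethylsilyl)oxy]cyclohexa-1,3-diene-1-carboxylate (racemic) | C[C@@H]1CC(OC(=O)c2c(C)cc(OC(=O)c3c(C)c(OCc4ccccc4)c(OCc4ccccc4)cc3OCc3ccccc3)cc2OCc2ccccc2)=CC(O[Si](C)(C)C)=C1C(=O)OCc1ccccc1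
F4 | step 2 | 1,3-bis(benzyloxy)-5-methylbenzene | Cc1cc(OCc2ccccc2)cc(OCc2ccccc2)c1
F5 | step 2 | 2,4-bis(benzyloxy)-6-methylbenzaldehyde | Cc1cc(OCc2ccccc2)cc(OCc2ccccc2)c1C=O
F6 | step 2 | 2,4-bis(benzyloxy)-6-methylphenyl formate | Cc1cc(OCc2ccccc2)cc(OCc2ccccc2)c1OC=O
F7 | step 2 | 2,4-bis(benzyloxy)-6-methylphenol | Cc1cc(OCc2ccccc2)cc(OCc2ccccc2)c1O
F8 | step 7 | 2-hydroxy-4-(methoxymethoxy)-6-methylbenzaldehyde | COCOc1cc(C)c(C=O)c(O)c1
F9 | step 7 | 2-(benzyloxy)-4-(methoxymethoxy)-6-methylbenzaldehyde | COCOc1cc(C)c(C=O)c(OCc2ccccc2)c1
F10 | step 7 | 2-(benzyloxy)-4-hydroxy-6-methylbenzaldehyde | Cc1cc(O)cc(OCc2ccccc2)c1C=O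
A1 | alternative 1 | benzyl 2-(benzyloxy)-4-({2-hydroxy-6-methyl-4-[(triisopropylsilyl)oxy]benzoyl}oxy)-6-methylbenzoate | Cc1cc(O[Si](C(C)C)(C(C)C)C(C)C)cc(O)c1C(=O)Oc1cc(C)c(C(=O)OCc2ccccc2)c(OCc2ccccc2)c1
A2 | alternative 1 | 3-(benzyloxy)-4-[(benzyloxy)carbonyl]-5-methylphenyl (2E)-5-diazo-3-methyl-4-oxopent-2-enoate | [N-]=[N+]=CC(=O)/C(C)=C/C(=O)Oc1cc(C)c(C(=O)OCc2ccccc2)c(OCc2ccccc2)c1
A3 | alternative 1 | (ethynyloxy)tri(propan-2-yl)silane | C#CO[Si](C(C)C)(C(C)C)C(C)C
A4 | alternative 1 | benzyl 2-(benzyloxy)-4-hydroxy-6-methylbenzoate | Cc1cc(O)cc(OCc2ccccc2)c1C(=O)OCc1ccccc1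
A5 | alternative 2 | 2-(3-hydroxy-4,6-dimethoxy-2-methylphenyl)-4,4-dimethyl-4,5-dihydro-1,3-oxazole | COc1cc(OC)c(C2=NC(C)(C)CO2)c(C)c1O
A6 | alternative 2 | 2-(5-chloro-2,4-dimethoxyphenyl)-4,4-dimethyl-4,5-dihydro-1,3-oxazole | COc1cc(OC)c(C2=NC(C)(C)CO2)cc1Cl
A7 | alternative 3 | benzyl 2-(benzyloxy)-4-[(2,4-dihydroxy-6-methylbenzoyl)oxy]-6-methylbenzoate | Cc1cc(OC(=O)c2c(C)cc(O)cc2O)cc(OCc2ccccc2)c1C(=O)OCc1ccccc1
A8 | alternative 3 | 6-(2,4-dioxopentyl)-2,2-dimethyl-4H-1,3-dioxin-4-one | CC(=O)CC(=O)CC1=CC(=O)OC(C)(C)O1
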